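I began with the easy step, the substrate, which two first-order steps carry onward, one to intermediate B and one to intermediate A, in the ratio 4.48.

| setting | oak | maple |
|---|---|---|
| substrate | 0.036 M | 0.036 M |
| time | 3.0 h |  |
| remark | a closed flask charged with all of it at once and left for 3.0 h | one stirred flow tank at steady state, fed with the mixture as stated, mean residence time 3.0 h |

- the set-up with the highest share of target in all that became target or side product, at the outlet or at the end ("none" if the first two lie within 2 percentage points) (oak / maple / none)
- share of target in all that became target or side product, at the outlet or at the end, oak
- share of target in all that became target or side product, at the outlet or at the end, maple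

- the stated concentrations are those of everything mixed, before any reaction; amounts are the same in each set-up
- run time (oak): 3.0 h

    intermediate B → target (k1 = 3.0 × 10⁻⁴ s⁻¹)
    substrate → intermediate B (k2 = 0.0026 s⁻¹)
    intermediate B → side product (k3 = 2.1 × 10⁻⁴ s⁻¹)
    intermediate A → target (k4 = 2.3 × 10⁻⁴ s⁻¹)
    substrate ⇌ dormant form (K5 = 0.84, k5 = 3.6 × 10⁻⁴ s⁻¹)
    substrate → intermediate A (k6 = 5.8 × 10⁻⁴ s⁻¹)

The substrate goes onward at 0.00318 s⁻¹, faster than intermediate B at 5.10 × 10⁻⁴ s⁻¹ or intermediate A at 2.3 × 10⁻⁴ s⁻¹, so in oak I counted it as turned over at the start. The dormant form delays some substrate, but that ratio stays, so 81.8% of what reacts goes through intermediate B and 18.2% through intermediate A. Intermediate A has one way on, to target, but intermediate B forks, with 58.8% of it becoming target and the rest side product.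

So I took as my rule the branching share, the part of the reacted substrate that ends as target once the intermediates have gone through: 66.3%. This is the selectivity at the end of the road.

But oak stops at 3.0 h, with 8.34% of what entered intermediate A and 0.405% of what entered intermediate B unreacted by my reckoning, which gives 65.8%. In maple, with 3.0 h as mean residence time, the outlet competes: 71.3% of the intermediate A formed and 84.6% of the intermediate B formed react before leaving, which gives 65.3%. The gap of 0.5 percentage points is below the margin, so I expected no winner.

The forecast said 65.8% for oak, 65.3% for maple and best none, since “set-ups differ by less than 2 points”. The simulation gave 65.8%, 65.3% and none.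

In oak, the conversion of substrate into intermediate B had half of its turnover up to 3.00 h behind it by 0.0636 h, and at 1.50 h, with substrate at 0.196% of the charge, intermediate A stood at 5.85% and intermediate B at 7.27%. At 3.00 h oak held 1.81% of intermediate A and 0.717% of intermediate B, and its share lay 0.50 points below the branching share.

The flask oak left until 5.0 h should stand close to the branching share of 66.3%, with 0.290% of the charge still intermediate A by my reckoning. That flask gave 66.2%, with 0.358% of intermediate A.

The numbers are assumed; the result is computed.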